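Start with the clock.

    free monomer + initiator → living end + monomer in chains (k1 = 34 L mol⁻¹ h⁻¹, Ea1 = 51.0 kJ mol⁻¹)
    free monomer + living end → monomer in chains + living end, rate k2*[living end]*[free monomer] (k2 = 130 L mol⁻¹ h⁻¹, Ea2 = 63.0 kJ mol⁻¹)
    monomer in chains + initiator ⇌ isomer of the product + initiator, rate k3*[initiator]*[monomer in chains] forward; the back reaction follows from the equilibrium constant (K3 = 3.2, k3 = 410 L mol⁻¹ h⁻¹, Ea3 = 45.0 kJ mol⁻¹, ΔH3 = −4.00 kJ mol⁻¹)
    pre-initiator ⇌ initiator (K4 = 0.80, k4 = 0.42 h⁻¹, Ea4 = 116 kJ mol⁻¹, ΔH4 = −8.00 kJ mol⁻¹)
    (constants at 60 °C)

in all of them: free monomer 20 mM; pre-initiator 0.50 mM; time 12 h
- autumn: temperature 60 °C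
- winter: temperature 90 °C
- midnight: temperature 30 °C

- constants are those at 60 °C; use the activation energies and enthalpies for any other temperature

- the best flask by amount of monomer in chains, in percent of the free monomer charged; "all alike" if 1.5 percentage points covers them all (autumn / winter / midnight / all alike)
- amount of monomer in chains at the end, in percent of the free monomer charged, autumn
- amount of monomer in chains at the end, in percent of the free monomer charged, winter
- amount of monomer in chains at the end, in percent of the free monomer charged, midnight

In the autumn flask monomer enters chains mainly through the propagation step, whose rate is its constant times living ends times free monomer. The bench rule of thumb counts every pre-initiator as a living end from the first moment. The living ends are then constant, the decay of free monomer is pseudo-first-order, and in the autumn flask you would expect 45.8 % of the free monomer left at the end.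

But the living ends have to be made first, so you should ask how long that takes. In autumn, pre-initiator becomes initiator at 0.42 h⁻¹. That initiator can fall back at 0.525 h⁻¹ or be captured by free monomer at 0.680 h⁻¹, and capture is faster than return, but by a ratio of just 1.30. Both therefore count, and together they give the release time, 4.22 h: the mean time a pre-initiator spends as pre-initiator, return trips counted, reckoned at the starting free monomer. Time spent as initiator adds 1.47 h, so the mean wait until a living end is 5.69 h.

Now let the living ends rise towards the charge with this wait as time constant and integrate the propagation rate in closed form. The run then counts as an effective time: the run time minus the wait multiplied by the fraction of the charge that has become living ends. For autumn that is 7.00 h, so my own reckoning leaves 63.4 % of the free monomer, and I do not reckon how the converted part divides between monomer in chains and isomer of the product.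

The border of the rule of thumb is the run time over the release time, which is 2.84 in autumn. At midnight, the relaxation half-life 53.7 h and the equilibrium constant 1.06 give a release time, by the forward step alone, of 150 h. The ratio there is 0.0799, so the midnight flask ends inside its lag and the rule of thumb has no ground.

The forecast names winter as best, with 29 % for autumn, 84 % for winter and 0.18 % for midnight. Of the cold flask it says “the strongly temperature-dependent release of initiator nearly stops”.

The simulation gives 33.9 % for autumn, 87.4 % for winter and 0.187 % for midnight, so winter is best, as forecast. Time overturns that order: after 120 h, the autumn flask holds 85.9 % as monomer in chains and the winter flask 45.9 %. The release time puts autumn pre-initiator at 24.1 % of its charge after 6.00 h, where 25.3 % stood. At midnight it gives 44.9 % after 120 h, where 47.0 % stood.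

(The rate constants were chosen freely; the rest is arithmetic.)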